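## Retrosynthetic overview

1. The 1,4-benzodioxane of target 19 is numbered O1, C2 (aryl), C3 (methyl), O4, C4a, C5 (OMe), C7 (propenyl), C8a. The strategy rests on the C5 oxygen being ortho to O4 (on the C4a–C5 edge) and not to O1: an acyl carbene hung on the C5 oxygen can reach O4 only, and its carbonyl carbon is the future C3 methyl.
2. Late disconnections: aryl O–Si; C7–propenyl (Suzuki–Miyaura on C7–Br); C3–CH3 back to C3–CH2OH; C5–OMe back to the phenol. These lead to tricyclic lactone 12, in which the C3 carbonyl is tied to the C5 oxygen.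
3. Key disconnection: O4–C3 and C2–C3 of 12, by [1,2]-shift ring expansion of the oxonium ylide from diazoacetate 9, a 2-aryl-1,3-benzodioxole carrying the ester on its C4 oxygen.
4. 9 comes from benzodioxolol 6; 6 comes from symmetrical 5-bromopyrogallol 2 and the dimethyl acetal 5 of O-silylated syringaldehyde.
5. Ring order: dioxole ring (step 4); lactone and dioxane rings together, at the expense of the dioxole (step 7); lactone opened again (step 8).

Key step: step 7

Assumption: the sense of induction of the tert-leucinate catalyst in this untested ylide shift cannot be derived from precedent; the route is written with the Rh2(PTTL)4 antipode that is found to lead to the (2R,3S) lactone.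

Abbreviation used in the step names: Ar = 3,5-dimethoxy-4-(triisopropylsilyloxy)phenyl.

## Route

Step 1
Reactants: 1 4-bromo-2,6-dimethoxyphenol
Product: 2 5-bromobenzene-1,2,3-triol (5-bromopyrogallol)
Conditions: BBr3 (3.5 equiv), CH2Cl2, −78 °C to rt; degassed H2O; argon
Reagents that add atoms: none
Why: BBr3 cleaves both aryl methyl ethers (Lewis-acid-assisted demethylation, bromide attacking the O-methyl carbon) without touching the aryl bromide, and gives the symmetrical triol, which is kept under argon because pyrogallols autoxidise.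

Step 2
Reactants: 3 syringaldehyde (4-hydroxy-3,5-dimethoxybenzaldehyde)
Product: 4 3,5-dimethoxy-4-(triisopropylsilyloxy)benzaldehyde
Conditions: TIPSCl, imidazole, DMAP (cat.), DMF, 50 °C
Reagents that add atoms: chlorotriisopropylsilane, CC(C)[Si](Cl)(C(C)C)C(C)C
Why: Imidazole-mediated O-silylation of the phenol, made more acidic by the para-formyl group, installs a bulky aryl silyl ether that should survive the weak acids, the carbene, the hydrides and the carbonate bases used later.

Step 3
Reactants: 4 3,5-dimethoxy-4-(triisopropylsilyloxy)benzaldehyde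
Product: 5 3,5-dimethoxy-4-(triisopropylsilyloxy)benzaldehyde dimethyl acetal
Conditions: HC(OMe)3, PPTS (cat.), MeOH, rt; Et3N quench
Reagents that add atoms: trimethyl orthoformate, COC(OC)OC; methanol, CO
Why: Acid-catalysed acetalisation, with the orthoformate as methoxy source and water scavenger, gives a transacetalisation donor that reacts under milder acid than the free aldehyde, and PPTS does not cleave the hindered aryl silyl ether.

Step 4
Reactants: 2 5-bromobenzene-1,2,3-triol; 5 3,5-dimethoxy-4-(triisopropylsilyloxy)benzaldehyde dimethyl acetal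
Product: 6 6-bromo-2-Ar-1,3-benzodioxol-4-ol (racemic at the acetal carbon)
Conditions: PPTS (10 mol %), toluene/THF (4:1), 70 °C, 5 Å MS, argon; Et3N quench
Reagents that add atoms: none
Why: PPTS ionises 5 to an aryl-stabilised oxocarbenium ion that is captured by two adjacent hydroxyls of 2 to close the five-membered dioxole (transacetalisation driven by removal of methanol); because 2 is symmetrical either adjacent pair gives the same constitution, and the racemic acetal carbon is of no consequence since it is re-formed in step 7.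

Step 5
Reactants: 6 6-bromo-2-Ar-1,3-benzodioxol-4-ol; 7 bromoacetyl bromide
Product: 8 6-bromo-2-Ar-1,3-benzodioxol-4-yl bromoacetate (racemic)
Conditions: pyridine, CH2Cl2, −20 to 0 °C
Reagents that add atoms: none
Why: O-acylation of the only free phenol by the acyl bromide, with pyridine scavenging HBr so that the acid-labile acetal is preserved, gives the aryl bromoacetate while the alkyl bromide terminus stays intact at low temperature.

Step 6
Reactants: 8 6-bromo-2-Ar-1,3-benzodioxol-4-yl bromoacetate
Product: 9 6-bromo-2-Ar-1,3-benzodioxol-4-yl diazoacetate (racemic)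
Conditions: TsNHNHTs (2 equiv), DBU (5 equiv), THF, 0 °C; aq. NaHCO3
Reagents that add atoms: N,N'-ditosylhydrazine, Cc1ccc(cc1)S(=O)(=O)NNS(=O)(=O)c1ccc(C)cc1
Why: The hydrazide anion displaces bromide (SN2) and two base-induced eliminations of p-toluenesulfinate unveil the diazo group under cold, non-acidic conditions that the aryl ester and the acetal should tolerate (diazoacetate synthesis from a bromoacetate).

Step 7
Reactants: 9 6-bromo-2-Ar-1,3-benzodioxol-4-yl diazoacetate
Product: 12 (2R,3S)-7-bromo-2-Ar-2,3-dihydro-1,4-benzodioxine-3-carboxylic acid lactonised onto the C5 oxygen (tricyclic lactone; aryl and carbonyl trans), via oxonium ylide 10 (not isolated), via oxocarbenium enolate zwitterion 11 (not isolated)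
Conditions: Rh2(PTTL)4 (2 mol %, antipode chosen for the (2R,3S) lactone; PTTL = N-phthaloyl-tert-leucinate), 4 Å MS, PhCF3, 0 °C, slow addition of 9 over 4 h (final 0.01 M), then rt
Reagents that add atoms: none
Why: Proposed new method: Rh2(PTTL)4 (divalent rhodium) expels N2 from 9 and the rhodium carbene is captured by a lone pair of O3 of the benzodioxole (the dioxole oxygen on C3a, ortho to the ester-bearing C4 and the only acetal oxygen the two-atom ester tether can reach) to give the rhodium-associated oxonium ylide 10, whose O3–C2 acetal bond then breaks heterolytically, assisted by O1 and the para-silyloxyaryl group, to the tethered oxocarbenium enolate 11, which collapses at carbon to 12 (net [1,2]-Stevens shift). The closest known reaction type is Rh2(OAc)4-catalysed intramolecular oxonium ylide formation at acetal oxygens followed by [1,2]-shift ring expansion, and, for asymmetric induction in a ylide [1,2]-shift, the copper-catalysed ring expansion of oxetanes to tetrahydrofurans; neither has been shown on a 1,3-benzodioxole, through an aryl diazoacetate tether, or with enantiocontrol in this setting. The lactone ring closes in the ylide-forming event (O3 onto the carbene carbon, six-membered, through the s-trans ester rotamer) and the dioxane ring closes in the C–C bond-forming event (enolate carbon onto the O1-oxocarbenium carbon, 6-endo-trig with respect to the C=O+ bond), so that the five-membered dioxole is expanded by one carbon. C3 is set by the enolate face that the migrating carbon takes up, which the tert-leucinate pocket can dictate only if the shift runs while rhodium is still bound to the ylide; C2 is set in the same bond formation relative to C3, the aryl group being expected to take the pseudo-equatorial site so that aryl and carbonyl end up trans, and the configuration of the racemic acetal carbon of 9 is erased in 11. The step needs the carbene to choose O3 over aromatic substitution at the benzodioxole C5–H and over dimerisation, and the shift to end on carbon and not on the enolate oxygen: the lone pair and the six-membered geometry favour ylide formation, the bromine at C6 deactivates C5, slow addition at high dilution suppresses dimerisation, and O-attack in 11 would need an eight-membered ring.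

Step 8
Reactants: 12 tricyclic lactone
Product: 13 (2R,3R)-7-bromo-3-(hydroxymethyl)-2-Ar-2,3-dihydro-1,4-benzodioxin-5-ol
Conditions: LiBH4 (2.5 equiv), THF, −20 to 0 °C; aq. NH4Cl
Reagents that add atoms: none
Why: Hydride reduction of the activated aryl ester opens the tether to the C5 phenol and the C3 hydroxymethyl group in one operation; it is chosen over basic alcoholysis because the C3 hydrogen of an ester, alpha to the carbonyl and beta to the O1 aryloxy group, would be exposed to epimerisation and E1cB ring opening, whereas fast low-temperature reduction should carry both stereocentres through unchanged (the descriptor at C3 changes only because of CIP priorities).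

Step 9
Reactants: 13 (2R,3R)-7-bromo-3-(hydroxymethyl)-2-Ar-2,3-dihydro-1,4-benzodioxin-5-ol
Product: 14 [(2R,3R)-7-bromo-5-methoxy-2-Ar-2,3-dihydro-1,4-benzodioxin-3-yl]methanol
Conditions: MeI (1.5 equiv), K2CO3, acetone, rt
Reagents that add atoms: iodomethane, CI
Why: Williamson methylation in which carbonate deprotonates only the phenol and not the primary alcohol, so the C5 oxygen is methylated selectively, while C2 cannot epimerise because its para-oxygen is still silylated.

Step 10
Reactants: 14 [(2R,3R)-7-bromo-5-methoxy-2-Ar-2,3-dihydro-1,4-benzodioxin-3-yl]methanol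
Product: 15 [(2R,3R)-7-bromo-5-methoxy-2-Ar-2,3-dihydro-1,4-benzodioxin-3-yl]methyl 4-methylbenzenesulfonate
Conditions: TsCl, Et3N, DMAP (cat.), CH2Cl2, 0 °C to rt
Reagents that add atoms: p-toluenesulfonyl chloride, Cc1ccc(cc1)S(Cl)(=O)=O
Why: DMAP-catalysed sulfonylation of the primary alcohol turns the hydroxyl into a leaving group without involving either stereocentre.

Step 11
Reactants: 15 [(2R,3R)-7-bromo-5-methoxy-2-Ar-2,3-dihydro-1,4-benzodioxin-3-yl]methyl 4-methylbenzenesulfonate
Product: 16 (2R,3R)-7-bromo-5-methoxy-3-methyl-2-Ar-2,3-dihydro-1,4-benzodioxine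
Conditions: LiBHEt3 (3 equiv), THF, 0 °C to rt; H2O
Reagents that add atoms: none
Why: LiBHEt3 displaces the primary tosylate by hydride (SN2 at the exocyclic CH2, so C3 keeps its configuration) to give the C3 methyl group, and the aryl bromide and the silyl ether should be inert to this reagent at these temperatures.

Step 12
Reactants: 16 (2R,3R)-7-bromo-5-methoxy-3-methyl-2-Ar-2,3-dihydro-1,4-benzodioxine; 17 (E)-prop-1-enylboronic acid
Product: 18 (2R,3R)-5-methoxy-3-methyl-7-[(E)-prop-1-enyl]-2-Ar-2,3-dihydro-1,4-benzodioxine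
Conditions: Pd(dppf)Cl2 (5 mol %), K2CO3, 1,4-dioxane/H2O (5:1), 80 °C
Reagents that add atoms: none
Why: Suzuki–Miyaura coupling at the unhindered C7–Br bond (oxidative addition to zerovalent palladium formed from the divalent palladium precatalyst, transmetalation, reductive elimination) transfers the propenyl group with retention of the E geometry and does not involve the sp3 stereocentres.

Step 13
Reactants: 18 (2R,3R)-5-methoxy-3-methyl-7-[(E)-prop-1-enyl]-2-Ar-2,3-dihydro-1,4-benzodioxine
Product: 19 4-[(2R,3R)-5-methoxy-3-methyl-7-[(E)-prop-1-enyl]-2,3-dihydro-1,4-benzodioxin-2-yl]-2,6-dimethoxyphenol (target, CNP0227775.1)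
Conditions: TBAF (1.2 equiv), AcOH (1.2 equiv), THF, 0 °C
Reagents that add atoms: none
Why: Fluoride cleaves the aryl Si–O bond (desilylation driven by Si–F bond formation) under acetic acid buffering at 0 °C, which should leave the (E)-propenyl group and both stereocentres untouched; C2, which becomes epimerisable through the para-quinone methide once the phenol is free, already has the thermodynamically preferred trans arrangement with aryl and methyl both pseudo-equatorial.

## Compound list

1 | 4-bromo-2,6-dimethoxyphenol | COc1cc(Br)cc(OC)c1O | starting material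
2 | 5-bromobenzene-1,2,3-triol | Oc1cc(Br)cc(O)c1O | intermediate
3 | syringaldehyde (4-hydroxy-3,5-dimethoxybenzaldehyde) | COc1cc(C=O)cc(OC)c1O | starting material
4 | 3,5-dimethoxy-4-(triisopropylsilyloxy)benzaldehyde | COc1cc(C=O)cc(OC)c1O[Si](C(C)C)(C(C)C)C(C)C | intermediate
5 | 3,5-dimethoxy-4-(triisopropylsilyloxy)benzaldehyde dimethyl acetal | COC(OC)c1cc(OC)c(O[Si](C(C)C)(C(C)C)C(C)C)c(OC)c1 | intermediate
6 | 6-bromo-2-[3,5-dimethoxy-4-(triisopropylsilyloxy)phenyl]-1,3-benzodioxol-4-ol (racemic) | Oc1cc(Br)cc2OC(c3cc(OC)c(O[Si](C(C)C)(C(C)C)C(C)C)c(OC)c3)Oc12 | intermediate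
7 | bromoacetyl bromide | BrCC(Br)=O | starting material
8 | 6-bromo-2-[3,5-dimethoxy-4-(triisopropylsilyloxy)phenyl]-1,3-benzodioxol-4-yl bromoacetate (racemic) | BrCC(=O)Oc1cc(Br)cc2OC(c3cc(OC)c(O[Si](C(C)C)(C(C)C)C(C)C)c(OC)c3)Oc12 | intermediate
9 | 6-bromo-2-[3,5-dimethoxy-4-(triisopropylsilyloxy)phenyl]-1,3-benzodioxol-4-yl diazoacetate (racemic) | [N-]=[N+]=CC(=O)Oc1cc(Br)cc2OC(c3cc(OC)c(O[Si](C(C)C)(C(C)C)C(C)C)c(OC)c3)Oc12 | intermediate
10 | oxonium ylide: dioxole O3 bonded to the ylide carbon, closing a six-membered 1,4-dioxin-2-one ring (drawn without rhodium) | Brc1cc2OC(=O)[CH-][O+]3C(c4cc(OC)c(O[Si](C(C)C)(C(C)C)C(C)C)c(OC)c4)Oc(c1)c23 | intermediate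
11 | oxocarbenium enolate zwitterion: 1,4-benzodioxin-2-olate carrying the O-aryl oxocarbenium of the silylated syringyl group on the neighbouring ring oxygen (drawn without rhodium) | Brc1cc2OC([O-])=COc2c(c1)[O+]=Cc1cc(OC)c(O[Si](C(C)C)(C(C)C)C(C)C)c(OC)c1 | intermediate
12 | tricyclic lactone: (2R,3S)-7-bromo-2-[3,5-dimethoxy-4-(triisopropylsilyloxy)phenyl]-2,3-dihydro-1,4-benzodioxine-3-carboxylic acid lactonised onto the C5 oxygen, aryl and carbonyl trans | Brc1cc2c3c(c1)O[C@H](c1cc(OC)c(O[Si](C(C)C)(C(C)C)C(C)C)c(OC)c1)[C@H](O3)C(=O)O2 | intermediate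
13 | (2R,3R)-7-bromo-3-(hydroxymethyl)-2-[3,5-dimethoxy-4-(triisopropylsilyloxy)phenyl]-2,3-dihydro-1,4-benzodioxin-5-ol | Brc1cc(O)c2c(c1)O[C@H](c1cc(OC)c(O[Si](C(C)C)(C(C)C)C(C)C)c(OC)c1)[C@@H](CO)O2 | intermediate
14 | [(2R,3R)-7-bromo-5-methoxy-2-[3,5-dimethoxy-4-(triisopropylsilyloxy)phenyl]-2,3-dihydro-1,4-benzodioxin-3-yl]methanol | Brc1cc(OC)c2c(c1)O[C@H](c1cc(OC)c(O[Si](C(C)C)(C(C)C)C(C)C)c(OC)c1)[C@@H](CO)O2 | intermediate
15 | [(2R,3R)-7-bromo-5-methoxy-2-[3,5-dimethoxy-4-(triisopropylsilyloxy)phenyl]-2,3-dihydro-1,4-benzodioxin-3-yl]methyl 4-methylbenzenesulfonate | Brc1cc(OC)c2c(c1)O[C@H](c1cc(OC)c(O[Si](C(C)C)(C(C)C)C(C)C)c(OC)c1)[C@@H](COS(=O)(=O)c1ccc(C)cc1)O2 | intermediate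
16 | (2R,3R)-7-bromo-5-methoxy-3-methyl-2-[3,5-dimethoxy-4-(triisopropylsilyloxy)phenyl]-2,3-dihydro-1,4-benzodioxine | Brc1cc(OC)c2c(c1)O[C@H](c1cc(OC)c(O[Si](C(C)C)(C(C)C)C(C)C)c(OC)c1)[C@@H](C)O2 | intermediate
17 | (E)-prop-1-enylboronic acid | C/C=C/B(O)O | starting material
18 | (2R,3R)-5-methoxy-3-methyl-7-[(E)-prop-1-enyl]-2-[3,5-dimethoxy-4-(triisopropylsilyloxy)phenyl]-2,3-dihydro-1,4-benzodioxine | C/C=C/c1cc(OC)c2c(c1)O[C@H](c1cc(OC)c(O[Si](C(C)C)(C(C)C)C(C)C)c(OC)c1)[C@@H](C)O2 | intermediate
19 | 4-[(2R,3R)-5-methoxy-3-methyl-7-[(E)-prop-1-enyl]-2,3-dihydro-1,4-benzodioxin-2-yl]-2,6-dimethoxyphenol | C/C=C/c1cc(OC)c2c(c1)O[C@H](c1cc(OC)c(O)c(OC)c1)[C@@H](C)O2 | target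

## Step count and risks

Total step count: 13. Longest linear sequence: 12 steps (syringaldehyde 3 through steps 2–13); the branch from 1 joins at step 4.

Steps most likely to fail:

1. Step 7 (proposed new method). The [1,2]-shift may occur only after rhodium has left the ylide, so that the enolate face is chosen without the chiral ligand and 12 forms with little enantiomeric excess. The carbene may also be diverted into aromatic substitution at the ring CH ortho to the ester oxygen or into dimerisation. Poor trans selectivity at C2 would be less serious, since C2 can be equilibrated toward trans through the para-quinone methide once the phenol is free.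
 Fallback, by known chemistry from the chiral pool, setting out from 1 and coming back at 16:
 - 1 is silylated (TIPSCl, imidazole, DMF) to (4-bromo-2,6-dimethoxyphenoxy)triisopropylsilane F1.
 - In parallel, commercial 5-bromo-2-hydroxy-3-methoxybenzaldehyde (COc1cc(Br)cc(C=O)c1O) and ethyl (S)-lactate (CCOC(=O)[C@H](C)O) are joined by Mitsunobu etherification (PPh3, DIAD, THF, inversion) to ethyl (2R)-2-(4-bromo-2-formyl-6-methoxyphenoxy)propanoate F2, whose stereocentre is the future C3.
 - Baeyer–Villiger (Dakin-type) oxidation with mCPBA in CH2Cl2 gives the aryl formate ethyl (2R)-2-[4-bromo-2-(formyloxy)-6-methoxyphenoxy]propanoate F3. Methanolysis (Et3N, MeOH) frees the phenol ethyl (2R)-2-(4-bromo-2-hydroxy-6-methoxyphenoxy)propanoate F4. TsOH in hot toluene closes this to the lactone (3R)-7-bromo-5-methoxy-3-methyl-2,3-dihydro-1,4-benzodioxin-2-one F5.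
 - Bromine–lithium exchange on F1 (n-BuLi, THF, −78 °C) gives [3,5-dimethoxy-4-(triisopropylsilyloxy)phenyl]lithium F6. It should add once to F5 at −78 °C, faster than it enolises the lactone, and after NH4Cl work-up give the keto phenol (2R)-2-(4-bromo-2-hydroxy-6-methoxyphenoxy)-1-[3,5-dimethoxy-4-(triisopropylsilyloxy)phenyl]propan-1-one F7.
 - NaBH4 in MeOH at 0 °C reduces F7 to (2R)-2-(4-bromo-2-hydroxy-6-methoxyphenoxy)-1-[3,5-dimethoxy-4-(triisopropylsilyloxy)phenyl]propan-1-ol F8 as both C1 epimers.
 - BF3·OEt2 in CH2Cl2 at −20 °C ionises the benzylic alcohol and lets the ortho phenol close the dioxane. Both epimers should converge on the trans isomer 16, from which steps 12 and 13 follow.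

2. Step 4. The aryl-stabilised oxocarbenium ion from 5 may alkylate the electron-rich ring of 2 at carbon, which is irreversible, in place of the reversible O,O-acetalisation. The acid-labile acetal 6 may also reopen during isolation.
 Fallback, setting out from 2 and 4 and coming back at 6 (step 3 is then not needed):
 - 2 is persilylated with hexamethyldisilazane to 5-bromo-1,2,3-tris(trimethylsilyloxy)benzene F9.
 - Aldehyde 4 and F9 are combined with catalytic TMSOTf in CH2Cl2 at −78 °C. This is an aprotic silyl-transfer acetalisation in which neither free phenol nor protic acid is present. It should give the trimethylsilyl ether of 6, {6-bromo-2-[3,5-dimethoxy-4-(triisopropylsilyloxy)phenyl]-1,3-benzodioxol-4-yl}oxytrimethylsilane F10.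
 - The labile aryl trimethylsilyl ether is removed with K2CO3 in MeOH at 0 °C to give 6.

3. Step 11. The hydride may attack the sulfur of the tosylate and return alcohol 14, may act as a base and eliminate toward the exocyclic enol ether, or may begin to reduce the aryl bromide if the reaction has to be forced.
 Fallback, setting out from 14 and coming back at 16:
 - Appel iodination (I2, PPh3, imidazole, CH2Cl2) converts 14 into (2R,3S)-7-bromo-3-(iodomethyl)-5-methoxy-2-[3,5-dimethoxy-4-(triisopropylsilyloxy)phenyl]-2,3-dihydro-1,4-benzodioxine F11.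
 - Radical deiodination with Bu3SnH (1.1 equiv) and AIBN in toluene at 80 °C gives 16. The primary alkyl iodide is abstracted far faster than the aryl bromide, and the primary radical should be trapped by the tin hydride before it can lose the aryloxy group.

Further compounds
F1 | step 7 | (4-bromo-2,6-dimethoxyphenoxy)triisopropylsilane | COc1cc(Br)cc(OC)c1O[Si](C(C)C)(C(C)C)C(C)C
F2 | step 7 | ethyl (2R)-2-(4-bromo-2-formyl-6-methoxyphenoxy)propanoate | CCOC(=O)[C@@H](C)Oc1c(C=O)cc(Br)cc1OC
F3 | step 7 | ethyl (2R)-2-[4-bromo-2-(formyloxy)-6-methoxyphenoxy]propanoate | CCOC(=O)[C@@H](C)Oc1c(OC=O)cc(Br)cc1OC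
F4 | step 7 | ethyl (2R)-2-(4-bromo-2-hydroxy-6-methoxyphenoxy)propanoate | CCOC(=O)[C@@H](C)Oc1c(O)cc(Br)cc1OC
F5 | step 7 | (3R)-7-bromo-5-methoxy-3-methyl-2,3-dihydro-1,4-benzodioxin-2-one | C[C@H]1Oc2c(OC)cc(Br)cc2OC1=O
F6 | step 7 | [3,5-dimethoxy-4-(triisopropylsilyloxy)phenyl]lithium | [Li]c1cc(OC)c(O[Si](C(C)C)(C(C)C)C(C)C)c(OC)c1
F7 | step 7 | (2R)-2-(4-bromo-2-hydroxy-6-methoxyphenoxy)-1-[3,5-dimethoxy-4-(triisopropylsilyloxy)phenyl]propan-1-one | C[C@@H](Oc1c(O)cc(Br)cc1OC)C(=O)c1cc(OC)c(O[Si](C(C)C)(C(C)C)C(C)C)c(OC)c1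
F8 | step 7 | (2R)-2-(4-bromo-2-hydroxy-6-methoxyphenoxy)-1-[3,5-dimethoxy-4-(triisopropylsilyloxy)phenyl]propan-1-ol (both C1 epimers) | C[C@@H](Oc1c(O)cc(Br)cc1OC)C(O)c1cc(OC)c(O[Si](C(C)C)(C(C)C)C(C)C)c(OC)c1
F9 | step 4 | 5-bromo-1,2,3-tris(trimethylsilyloxy)benzene | C[Si](C)(C)Oc1cc(Br)cc(O[Si](C)(C)C)c1O[Si](C)(C)C
F10 | step 4 | {6-bromo-2-[3,5-dimethoxy-4-(triisopropylsilyloxy)phenyl]-1,3-benzodioxol-4-yl}oxytrimethylsilane (racemic) | C[Si](C)(C)Oc1cc(Br)cc2OC(c3cc(OC)c(O[Si](C(C)C)(C(C)C)C(C)C)c(OC)c3)Oc12
F11 | step 11 | (2R,3S)-7-bromo-3-(iodomethyl)-5-methoxy-2-[3,5-dimethoxy-4-(triisopropylsilyloxy)phenyl]-2,3-dihydro-1,4-benzodioxine | Brc1cc(OC)c2c(c1)O[C@H](c1cc(OC)c(O[Si](C(C)C)(C(C)C)C(C)C)c(OC)c1)[C@@H](CI)O2
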